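## Retrosynthetic overview

1. The plan rests on C3 of chroman 2: a CH bonded to ring D, to the benzylic C4H2 on ring A and to C2H2–O. That is the boron-bearing carbon of ArD–CH(Bpin)–CH2–ArA (28) once one CH2 is inserted into its C–B bond. Target ⇐ hydrogenolysis ⇐ Mitsunobu closure of chroman 2 ⇐ alcohol 31 ⇐ boronate 28.
2. 28 ⇐ three-component conjunctive coupling of the aryllithium from bromide 19, vinylboronate 25 and ring A triflate 24. It forms the C3–ring D bond and the C4–C4a bond of chroman 2 and sets C3.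
3. 19 (trans chroman 1) ⇐ Friedel–Crafts closure of C4–C4a ⇐ aryl ether 18 ⇐ diol 16 ⇐ auxiliary-controlled syn-aldol of ring B arylacetyl imide 13 with ring D aldehyde 5 (C3–C4 bond, C3 centre).
4. 5 comes from 5-bromoresorcinol, 13 from 2-hydroxy-4,5-dimethoxybenzaldehyde, 24 from 4-(benzyloxy)-2-hydroxybenzaldehyde.
5. Ring order: rings A, B and D are bought as arenes; the pyran ring of chroman 1 closes in step 11 and that of chroman 2 in step 19.

Key step: step 15

Notation in names: Ar* = 5-(benzyloxy)-3-methoxy-2-{(3R,4S)-7-(benzyloxy)-3-[2-(benzyloxy)-4,5-dimethoxyphenyl]chroman-4-yl}phenyl (compound 19 without its bromine); ArA = 4-(benzyloxy)-2-(methoxymethoxy)phenyl; Bpin = pinacol boronate.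

Assumption: the (Sp,Sp) enantiomer of the ferrocenyl bisphosphine is taken as the one that leads to the R boronate 28; a model coupling with a simple ortho-substituted aryllithium fixes the sense, and the mirror-image ligand is used if it is opposite.

## Route

Step 1
Reactants: 1 5-bromoresorcinol
Product: 3 2-bromo-4,6-dihydroxybenzaldehyde, via aryl iminium chloride 2 (not isolated)
Conditions: POCl3, DMF, MeCN, 0 °C to rt; then H2O, 50 °C
Reagents that add atoms: N,N-dimethylformamide CN(C)C=O; water O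
Why: Vilsmeier–Haack formylation should enter para to one hydroxyl and ortho to the other, as it does with orcinol, and hydrolysis of the iminium salt releases the aldehyde.

Step 2
Reactants: 3 2-bromo-4,6-dihydroxybenzaldehyde
Product: 4 4-(benzyloxy)-2-bromo-6-hydroxybenzaldehyde
Conditions: BnBr (1.05 equiv), NaHCO3, KI (cat.), MeCN, 60 °C
Reagents that add atoms: benzyl bromide BrCc1ccccc1
Why: Williamson etherification under a weak base should touch only the hydroxyl para to the formyl group, because the ortho hydroxyl is held in a hydrogen bond to the carbonyl and is less acidic.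

Step 3
Reactants: 4 4-(benzyloxy)-2-bromo-6-hydroxybenzaldehyde
Product: 5 4-(benzyloxy)-2-bromo-6-methoxybenzaldehyde
Conditions: MeI, K2CO3, DMF, rt
Reagents that add atoms: iodomethane CI
Why: Williamson methylation of the remaining chelated phenol with the stronger carbonate base completes the ring D pattern (methoxy ortho, benzyloxy para to the formyl group, bromine at the other ortho position).

Step 4
Reactants: 6 2-hydroxy-4,5-dimethoxybenzaldehyde
Product: 7 2-(benzyloxy)-4,5-dimethoxybenzaldehyde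
Conditions: BnBr, K2CO3, DMF, 60 °C
Reagents that add atoms: benzyl bromide BrCc1ccccc1
Why: Williamson benzylation of the single phenol masks the ring B hydroxyl as the ether that is removed only in the last step.

Step 5
Reactants: 7 2-(benzyloxy)-4,5-dimethoxybenzaldehyde
Product: 9 [2-(benzyloxy)-4,5-dimethoxyphenyl]acetonitrile, via N-formyl vinyl sulfone 8 (not isolated)
Conditions: TosMIC, t-BuOK, DME, −40 °C; then MeOH, reflux
Reagents that add atoms: tosylmethyl isocyanide Cc1ccc(cc1)S(=O)(=O)C[N+]#[C-]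
Why: van Leusen reductive cyanation should give the nitrile with one more carbon, the TosMIC anion adding to the carbonyl, the oxazoline opening to the N-formyl vinyl sulfone and methoxide then removing the formyl group and expelling sulfinate.

Step 6
Reactants: 9 [2-(benzyloxy)-4,5-dimethoxyphenyl]acetonitrile
Product: 10 [2-(benzyloxy)-4,5-dimethoxyphenyl]acetic acid
Conditions: KOH, EtOH/H2O, reflux; then HCl (aq)
Reagents that add atoms: potassium hydroxide [K+].[OH-]; water O
Why: alkaline nitrile hydrolysis should give the arylacetic acid, benzyl and methyl aryl ethers being inert to hydroxide.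

Step 7
Reactants: 10 [2-(benzyloxy)-4,5-dimethoxyphenyl]acetic acid; 11 (S)-4-benzyl-2-oxazolidinone
Product: 13 (S)-4-benzyl-3-{[2-(benzyloxy)-4,5-dimethoxyphenyl]acetyl}oxazolidin-2-one, via mixed pivalic anhydride 12 (not isolated)
Conditions: PivCl, Et3N, THF, −20 to 0 °C; then 11, LiCl, rt
Reagents that add atoms: none
Why: N-acylation of the oxazolidinone by the mixed anhydride should occur at the less hindered arylacetyl carbonyl under LiCl and Et3N activation and leaves the auxiliary centre untouched.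

Step 8
Reactants: 13 (S)-4-benzyl-3-{[2-(benzyloxy)-4,5-dimethoxyphenyl]acetyl}oxazolidin-2-one; 5 4-(benzyloxy)-2-bromo-6-methoxybenzaldehyde
Product: 15 (S)-4-benzyl-3-[(2S,3S)-2-[2-(benzyloxy)-4,5-dimethoxyphenyl]-3-[4-(benzyloxy)-2-bromo-6-methoxyphenyl]-3-hydroxypropanoyl]oxazolidin-2-one, via Z-dibutylboron enolate 14 (not isolated)
Conditions: Bu2BOTf, i-Pr2NEt, CH2Cl2, 0 °C; 5, −78 to 0 °C; then pH 7 buffer, MeOH, H2O2
Reagents that add atoms: none
Why: in this Evans syn-aldol addition the Z boron enolate should react through a chair Zimmerman–Traxler transition state on the face away from the auxiliary benzyl group, which sets the α-carbon as 2S (the later 3R centre of chroman 1) and the carbinol as 3S, a centre that is erased in step 11.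

Step 9
Reactants: 15 syn-aldol imide
Product: 16 (1S,2R)-1-[4-(benzyloxy)-2-bromo-6-methoxyphenyl]-2-[2-(benzyloxy)-4,5-dimethoxyphenyl]propane-1,3-diol
Conditions: LiBH4, MeOH (1 equiv), THF, 0 °C
Reagents that add atoms: none
Why: reductive cleavage of the N-acyl oxazolidinone with LiBH4 should give the primary alcohol and return the auxiliary, the aryl bromide and the α-aryl centre being untouched at 0 °C.

Step 10
Reactants: 16 diol; 17 3-(benzyloxy)phenol
Product: 18 (1S,2R)-1-[4-(benzyloxy)-2-bromo-6-methoxyphenyl]-2-[2-(benzyloxy)-4,5-dimethoxyphenyl]-3-[3-(benzyloxy)phenoxy]propan-1-ol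
Conditions: PPh3, DIAD, THF, 0 °C to rt
Reagents that add atoms: none
Why: Mitsunobu etherification should engage only the primary hydroxyl, because the secondary benzylic hydroxyl is shielded by the 2,6-disubstituted ring D, so the ring A phenol is attached at the later C2 of chroman 1 without touching a stereocentre.

Step 11
Reactants: 18 aryl ether alcohol
Product: 19 (3R,4S)-7-(benzyloxy)-3-[2-(benzyloxy)-4,5-dimethoxyphenyl]-4-[4-(benzyloxy)-2-bromo-6-methoxyphenyl]chromane
Conditions: Bi(OTf)3 (5 mol %), CH2Cl2/HFIP (4:1), high dilution, −20 to 0 °C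
Reagents that add atoms: none
Why: in this intramolecular Friedel–Crafts alkylation the benzylic alcohol ionises to a cation stabilised by the para-benzyloxy and ortho-methoxy groups of ring D, ring A attacks through its position para to the benzyloxy group to close the six-membered ring, and allylic 1,3-strain between the ortho substituents of ring D and C3 holds C3–H in the plane of the cation so that ring A adds anti to ring B and sets C4 as S (trans).

Step 12
Reactants: 20 4-(benzyloxy)-2-hydroxybenzaldehyde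
Product: 21 4-(benzyloxy)-2-(methoxymethoxy)benzaldehyde
Conditions: MOMCl, i-Pr2NEt, CH2Cl2, 0 °C to rt
Reagents that add atoms: chloromethyl methyl ether COCCl
Why: acetal formation with MOMCl under amine base masks the phenol that later closes chroman 2 as an ether stable to organolithium reagents and palladium catalysis.

Step 13
Reactants: 21 4-(benzyloxy)-2-(methoxymethoxy)benzaldehyde
Product: 23 4-(benzyloxy)-2-(methoxymethoxy)phenol, via aryl formate 22 (not isolated)
Conditions: mCPBA, CH2Cl2, 0 °C to rt; then K2CO3 (cat.), MeOH, rt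
Reagents that add atoms: 3-chloroperoxybenzoic acid OOC(=O)c1cccc(Cl)c1
Why: Baeyer–Villiger oxidation of the Dakin type should insert oxygen between the formyl carbon and the ring, whose ortho and para alkoxy groups favour aryl migration, and methanolysis of the formate frees the phenol.

Step 14
Reactants: 23 4-(benzyloxy)-2-(methoxymethoxy)phenol
Product: 24 4-(benzyloxy)-2-(methoxymethoxy)phenyl trifluoromethanesulfonate
Conditions: PhNTf2, Et3N, DMAP (cat.), CH2Cl2, rt
Reagents that add atoms: N-phenylbis(trifluoromethanesulfonimide) O=S(=O)(N(c1ccccc1)S(=O)(=O)C(F)(F)F)C(F)(F)F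
Why: O-sulfonylation of the phenoxide with PhNTf2 gives the aryl triflate needed for oxidative addition under conditions mild enough for the MOM acetal.

Step 15
Reactants: 19 bromide of chroman 1; 25 vinylboronic acid pinacol ester; 24 ring A triflate
Product: 28 secondary pinacol boronate (R)-Ar*CH(Bpin)CH2ArA, via aryllithium 26 (not isolated), via lithium vinylborate complex 27 (not isolated)
Conditions: t-BuLi (2 equiv), THF, −78 °C; 25, −78 to 0 °C; then 24, Pd(OAc)2 (3 mol %), (Sp,Sp)-MandyPhos [1,1′-bis(diphenylphosphino)-2,2′-bis(α-dimethylaminobenzyl)ferrocene] (3.6 mol %), KOTf, THF, 60 °C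
Reagents that add atoms: none
Why: Bromine–lithium exchange at −78 °C gives aryllithium 26, which is trapped at once by 25 as the four-coordinate borate 27, so that it has no time to take the doubly benzylic C4 hydrogen of chroman 1. Zerovalent palladium, formed from Pd(OAc)2 and the chiral bisphosphine, adds oxidatively to triflate 24; the cationic arylpalladium species binds the vinyl group of 27 and induces a 1,2-metalate shift in which ring D moves from boron to the α-carbon while palladium takes the β-carbon, and reductive elimination then forms the CH2–ring A bond. The closest known reaction type is the enantioselective palladium-catalysed conjunctive cross-coupling of aryllithium-derived vinylboron ate complexes with aryl triflates, applied here to an unusually hindered migrating aryl group. No ring is closed: the step forms the bond from the future C3 of chroman 2 to ring D and the future C4–C4a bond. The new stereocentre (R) is set by the chiral ligand, which selects the alkene face that binds palladium during the metalate shift, the two centres of chroman 1 being remote. The step needs the metalate shift to win over direct transfer of the vinyl or aryl group to palladium and needs a halide-free cationic palladium centre; the triflate leaving group, KOTf (which removes the LiBr of the exchange as KBr) and the electron-rich, readily migrating ring D should secure this.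

Step 16
Reactants: 28 secondary pinacol boronate
Product: 30 primary pinacol boronate (R)-Ar*CH(CH2Bpin)CH2ArA, via chloromethyl borate complex 29 (not isolated)
Conditions: BrCH2Cl, n-BuLi, THF, −78 °C to rt
Reagents that add atoms: bromochloromethane ClCBr
Why: in this Matteson homologation chloromethyllithium made in the flask adds to boron and the ring D-bearing carbon migrates to the CH2 with loss of chloride and retention of configuration, so the stereocentre is kept and boron moves to the later C2 of chroman 2.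

Step 17
Reactants: 30 primary pinacol boronate
Product: 31 (R)-2-Ar*-3-ArA-propan-1-ol
Conditions: H2O2 (30 %), NaOH (aq), THF, 0 °C to rt
Reagents that add atoms: hydrogen peroxide OO
Why: oxidation of the carbon–boron bond with alkaline hydrogen peroxide (1,2-shift from boron to oxygen) should give the primary alcohol, the stereocentre being one carbon away and untouched.

Step 18
Reactants: 31 MOM-protected alcohol
Product: 32 (R)-2-Ar*-3-[4-(benzyloxy)-2-hydroxyphenyl]propan-1-ol
Conditions: HCl (cat.), MeOH/THF, 40 °C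
Reagents that add atoms: none
Why: acid-catalysed methanolysis of the MOM acetal frees the ring A phenol while the benzyl ethers and aryl methyl ethers stay in place.

Step 19
Reactants: 32 phenol alcohol
Product: 33 tetrabenzyl ether of the target [(3R)-7-(benzyloxy)-3-Ar*-chromane]
Conditions: PPh3, DIAD, THF, 0 °C to rt
Reagents that add atoms: none
Why: intramolecular Mitsunobu etherification (6-exo displacement at the primary carbon by the phenol) closes the pyran ring of chroman 2 without touching the C3 centre.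

Step 20
Reactants: 33 tetrabenzyl ether
Product: 34 (3R,4S)-3-(2-hydroxy-4,5-dimethoxyphenyl)-4-{4-hydroxy-2-[(3R)-7-hydroxychroman-3-yl]-6-methoxyphenyl}chroman-7-ol (target)
Conditions: H2 (1 atm), Pd/C, EtOAc/MeOH, rt
Reagents that add atoms: none
Why: hydrogenolysis over palladium on carbon should cleave the four benzyl ethers and leave the methyl ethers, the chroman C–O bonds and the three stereocentres untouched.

## Compound list

1 | 5-bromoresorcinol | Oc1cc(O)cc(Br)c1 | starting material
2 | N-[(2-bromo-4,6-dihydroxyphenyl)methylidene]-N-methylmethanaminium chloride | C[N+](C)=Cc1c(O)cc(O)cc1Br.[Cl-] | intermediate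
3 | 2-bromo-4,6-dihydroxybenzaldehyde | O=Cc1c(O)cc(O)cc1Br | intermediate
4 | 4-(benzyloxy)-2-bromo-6-hydroxybenzaldehyde | O=Cc1c(O)cc(OCc2ccccc2)cc1Br | intermediate
5 | 4-(benzyloxy)-2-bromo-6-methoxybenzaldehyde | COc1cc(OCc2ccccc2)cc(Br)c1C=O | intermediate
6 | 2-hydroxy-4,5-dimethoxybenzaldehyde | COc1cc(O)c(C=O)cc1OC | starting material
7 | 2-(benzyloxy)-4,5-dimethoxybenzaldehyde | COc1cc(OCc2ccccc2)c(C=O)cc1OC | intermediate
8 | N-{2-[2-(benzyloxy)-4,5-dimethoxyphenyl]-1-tosylethenyl}formamide | COc1cc(OCc2ccccc2)c(C=C(NC=O)S(=O)(=O)c2ccc(C)cc2)cc1OC | intermediate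
9 | [2-(benzyloxy)-4,5-dimethoxyphenyl]acetonitrile | COc1cc(OCc2ccccc2)c(CC#N)cc1OC | intermediate
10 | [2-(benzyloxy)-4,5-dimethoxyphenyl]acetic acid | COc1cc(OCc2ccccc2)c(CC(O)=O)cc1OC | intermediate
11 | (S)-4-benzyl-2-oxazolidinone | O=C1N[C@@H](Cc2ccccc2)CO1 | starting material
12 | mixed pivalic anhydride of acid 10 | COc1cc(OCc2ccccc2)c(CC(=O)OC(=O)C(C)(C)C)cc1OC | intermediate
13 | (S)-4-benzyl-3-{[2-(benzyloxy)-4,5-dimethoxyphenyl]acetyl}oxazolidin-2-one | COc1cc(OCc2ccccc2)c(CC(=O)N2[C@@H](Cc3ccccc3)COC2=O)cc1OC | intermediate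
14 | Z-dibutylboron enolate of imide 13 | CCCCB(CCCC)O/C(=C\c1cc(OC)c(OC)cc1OCc1ccccc1)N1[C@@H](Cc2ccccc2)COC1=O | intermediate
15 | (S)-4-benzyl-3-[(2S,3S)-2-[2-(benzyloxy)-4,5-dimethoxyphenyl]-3-[4-(benzyloxy)-2-bromo-6-methoxyphenyl]-3-hydroxypropanoyl]oxazolidin-2-one | O=C1OC[C@H](Cc2ccccc2)N1C(=O)[C@@H](c1cc(OC)c(OC)cc1OCc1ccccc1)[C@H](O)c1c(OC)cc(OCc2ccccc2)cc1Br | intermediate
16 | (1S,2R)-1-[4-(benzyloxy)-2-bromo-6-methoxyphenyl]-2-[2-(benzyloxy)-4,5-dimethoxyphenyl]propane-1,3-diol | OC[C@@H](c1cc(OC)c(OC)cc1OCc1ccccc1)[C@H](O)c1c(OC)cc(OCc2ccccc2)cc1Br | intermediate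
17 | 3-(benzyloxy)phenol | Oc1cccc(OCc2ccccc2)c1 | starting material
18 | (1S,2R)-1-[4-(benzyloxy)-2-bromo-6-methoxyphenyl]-2-[2-(benzyloxy)-4,5-dimethoxyphenyl]-3-[3-(benzyloxy)phenoxy]propan-1-ol | C(Oc1cccc(OCc2ccccc2)c1)[C@@H](c1cc(OC)c(OC)cc1OCc1ccccc1)[C@H](O)c1c(OC)cc(OCc2ccccc2)cc1Br | intermediate
19 | (3R,4S)-7-(benzyloxy)-3-[2-(benzyloxy)-4,5-dimethoxyphenyl]-4-[4-(benzyloxy)-2-bromo-6-methoxyphenyl]chromane | COc1cc(OCc2ccccc2)c(cc1OC)[C@@H]1COc2cc(OCc3ccccc3)ccc2[C@H]1c1c(OC)cc(OCc2ccccc2)cc1Br | intermediate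
20 | 4-(benzyloxy)-2-hydroxybenzaldehyde | O=Cc1ccc(OCc2ccccc2)cc1O | starting material
21 | 4-(benzyloxy)-2-(methoxymethoxy)benzaldehyde | COCOc1cc(OCc2ccccc2)ccc1C=O | intermediate
22 | 4-(benzyloxy)-2-(methoxymethoxy)phenyl formate | COCOc1cc(OCc2ccccc2)ccc1OC=O | intermediate
23 | 4-(benzyloxy)-2-(methoxymethoxy)phenol | COCOc1cc(OCc2ccccc2)ccc1O | intermediate
24 | 4-(benzyloxy)-2-(methoxymethoxy)phenyl trifluoromethanesulfonate | COCOc1cc(OCc2ccccc2)ccc1OS(=O)(=O)C(F)(F)F | intermediate
25 | vinylboronic acid pinacol ester | C=CB1OC(C)(C)C(C)(C)O1 | starting material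
26 | aryllithium Ar*–Li (19 with lithium in place of bromine) | COc1cc(OCc2ccccc2)c(cc1OC)[C@@H]1COc2cc(OCc3ccccc3)ccc2[C@H]1c1c(OC)cc(OCc2ccccc2)cc1[Li] | intermediate
27 | lithium Ar*(vinyl)(pinacolato)borate | COc1cc(OCc2ccccc2)c(cc1OC)[C@@H]1COc2cc(OCc3ccccc3)ccc2[C@H]1c1c(OC)cc(OCc2ccccc2)cc1[B-]1(C=C)OC(C)(C)C(C)(C)O1.[Li+] | intermediate
28 | (R)-Ar*CH(Bpin)CH2ArA, secondary pinacol boronate | COc1cc(OCc2ccccc2)c(cc1OC)[C@@H]1COc2cc(OCc3ccccc3)ccc2[C@H]1c1c(OC)cc(OCc2ccccc2)cc1[C@@H](Cc1ccc(OCc2ccccc2)cc1OCOC)B1OC(C)(C)C(C)(C)O1 | intermediate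
29 | lithium (chloromethyl)borate complex of 28 | COc1cc(OCc2ccccc2)c(cc1OC)[C@@H]1COc2cc(OCc3ccccc3)ccc2[C@H]1c1c(OC)cc(OCc2ccccc2)cc1[C@@H](Cc1ccc(OCc2ccccc2)cc1OCOC)[B-]1(CCl)OC(C)(C)C(C)(C)O1.[Li+] | intermediate
30 | (R)-Ar*CH(CH2Bpin)CH2ArA, primary pinacol boronate | COc1cc(OCc2ccccc2)c(cc1OC)[C@@H]1COc2cc(OCc3ccccc3)ccc2[C@H]1c1c(OC)cc(OCc2ccccc2)cc1[C@@H](Cc1ccc(OCc2ccccc2)cc1OCOC)CB1OC(C)(C)C(C)(C)O1 | intermediate
31 | (R)-2-Ar*-3-ArA-propan-1-ol | COc1cc(OCc2ccccc2)c(cc1OC)[C@@H]1COc2cc(OCc3ccccc3)ccc2[C@H]1c1c(OC)cc(OCc2ccccc2)cc1[C@@H](Cc1ccc(OCc2ccccc2)cc1OCOC)CO | intermediate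
32 | (R)-2-Ar*-3-[4-(benzyloxy)-2-hydroxyphenyl]propan-1-ol | COc1cc(OCc2ccccc2)c(cc1OC)[C@@H]1COc2cc(OCc3ccccc3)ccc2[C@H]1c1c(OC)cc(OCc2ccccc2)cc1[C@@H](Cc1ccc(OCc2ccccc2)cc1O)CO | intermediate
33 | (3R)-7-(benzyloxy)-3-Ar*-chromane, tetrabenzyl ether of the target | COc1cc(OCc2ccccc2)c(cc1OC)[C@@H]1COc2cc(OCc3ccccc3)ccc2[C@H]1c1c(OC)cc(OCc2ccccc2)cc1[C@@H]1COc2cc(OCc3ccccc3)ccc2C1 | intermediate
34 | (3R,4S)-3-(2-hydroxy-4,5-dimethoxyphenyl)-4-{4-hydroxy-2-[(3R)-7-hydroxychroman-3-yl]-6-methoxyphenyl}chroman-7-ol | COc1cc(O)c([C@@H]2COc3cc(O)ccc3[C@H]2c2c(OC)cc(O)cc2[C@@H]2COc3cc(O)ccc3C2)cc1OC | target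

## Step count and risks

Total steps: 20. Longest linear sequence: 14 steps (steps 4 to 11, then 15 to 20).

The three steps most likely to fail:

1. Step 15. The congested ring D may add to boron or migrate too slowly. Then proton transfer from the doubly benzylic C4–H to the aryllithium, direct Suzuki-type transfer of the vinyl group, or weak ligand control against the existing centres could take over. The fallback replaces the metalate shift by a classical auxiliary-controlled enolate alkylation, sets out from 19 (with 21 for the electrophile) and returns at 31, so steps 16 and 17 are skipped as well. Palladium-catalysed coupling of 19 with the Reformatsky reagent BrZnCH2CO2Et (Pd(P(t-Bu)3)2, THF) would give the ethyl arylacetate F1. LiOH hydrolysis gives the arylacetic acid F2, pivaloyl chloride and Et3N convert it into the mixed anhydride F3, and (R)-4-benzyl-2-oxazolidinone with LiCl gives the imide F4. Aldehyde 21 is reduced with NaBH4 to the benzyl alcohol F5, and an Appel reaction (CBr4, PPh3) gives the benzyl bromide F6, used at once. The sodium enolate of F4 (NaN(SiMe3)2, THF, −78 °C) is alkylated by F6 on the face away from the auxiliary benzyl group to give the alkylated imide F7 with the R centre. LiBH4 reduction of F7 gives alcohol 31.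

2. Step 11. The cation may be captured by the benzyloxy oxygen of ring B (closure to a dihydrobenzofuran with loss of benzyl). It may lose the C3 proton to a stilbene, with erosion of the C3 configuration on reprotonation. Ring closure may also occur ortho instead of para to the benzyloxy group of ring A. The fallback is a base-mediated ortho-quinone methide annulation, which has no cation next to C3 and also bypasses steps 7 to 10; it sets out from 5, 17 and 10 and returns at 19. The bromomagnesium phenoxide of 17 (EtMgBr, toluene) is hydroxyalkylated at its free ortho position by aldehyde 5 to give the benzhydrol F8. Sodium p-toluenesulfinate and formic acid convert it into the sulfone F9. Base (Cs2CO3) releases the ortho-quinone methide F10. F10 undergoes Michael addition–lactonisation with the ammonium enolate formed from anhydride 12 (from acid 10) and a chiral isothiourea catalyst such as benzotetramisole, in the enantiomer that gives 4S. Base equilibration at C3 then gives the trans lactone F11. LiBH4 reduction gives the phenol alcohol F12, and Mitsunobu closure (PPh3, DIAD) gives 19.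

3. Step 16. Addition of the short-lived chloromethyllithium to the crowded secondary boronate may be slow or reversible, so that the carbenoid decomposes before capture or a second insertion occurs. The fallback uses vinylation and oxidative cleavage instead of carbenoid insertion, sets out from 28 and returns at 31. Zweifel olefination (vinyllithium, then I2 and NaOMe) gives, with retention at the migrating carbon, the terminal alkene F13. Dihydroxylation (OsO4 cat., NMO) gives the diol F14. NaIO4 cleaves it to the aldehyde F15, which is reduced at once with NaBH4, before the α-aryl aldehyde can enolise, to give alcohol 31.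

## Further compounds

F1 | step 15 | ethyl 2-Ar*-acetate (19 with CH2CO2Et in place of Br) | COc1cc(OCc2ccccc2)c(cc1OC)[C@@H]1COc2cc(OCc3ccccc3)ccc2[C@H]1c1c(OC)cc(OCc2ccccc2)cc1CC(=O)OCC
F2 | step 15 | 2-Ar*-acetic acid | COc1cc(OCc2ccccc2)c(cc1OC)[C@@H]1COc2cc(OCc3ccccc3)ccc2[C@H]1c1c(OC)cc(OCc2ccccc2)cc1CC(O)=O
F3 | step 15 | mixed pivalic anhydride of F2 | COc1cc(OCc2ccccc2)c(cc1OC)[C@@H]1COc2cc(OCc3ccccc3)ccc2[C@H]1c1c(OC)cc(OCc2ccccc2)cc1CC(=O)OC(=O)C(C)(C)C
F4 | step 15 | (R)-4-benzyl-3-(2-Ar*-acetyl)oxazolidin-2-one | COc1cc(OCc2ccccc2)c(cc1OC)[C@@H]1COc2cc(OCc3ccccc3)ccc2[C@H]1c1c(OC)cc(OCc2ccccc2)cc1CC(=O)N1[C@H](Cc2ccccc2)COC1=O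
F5 | step 15 | [4-(benzyloxy)-2-(methoxymethoxy)phenyl]methanol | COCOc1cc(OCc2ccccc2)ccc1CO
F6 | step 15 | 4-(benzyloxy)-1-(bromomethyl)-2-(methoxymethoxy)benzene | COCOc1cc(OCc2ccccc2)ccc1CBr
F7 | step 15 | (R)-4-benzyl-3-[(2R)-2-Ar*-3-ArA-propanoyl]oxazolidin-2-one | COc1cc(OCc2ccccc2)c(cc1OC)[C@@H]1COc2cc(OCc3ccccc3)ccc2[C@H]1c1c(OC)cc(OCc2ccccc2)cc1[C@@H](Cc1ccc(OCc2ccccc2)cc1OCOC)C(=O)N1[C@H](Cc2ccccc2)COC1=O
F8 | step 11 | 5-(benzyloxy)-2-{[4-(benzyloxy)-2-bromo-6-methoxyphenyl](hydroxy)methyl}phenol (racemic) | OC(c1ccc(OCc2ccccc2)cc1O)c1c(OC)cc(OCc2ccccc2)cc1Br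
F9 | step 11 | 5-(benzyloxy)-2-{[4-(benzyloxy)-2-bromo-6-methoxyphenyl](tosyl)methyl}phenol (racemic) | Cc1ccc(cc1)S(=O)(=O)C(c1ccc(OCc2ccccc2)cc1O)c1c(OC)cc(OCc2ccccc2)cc1Br
F10 | step 11 | 3-(benzyloxy)-6-[4-(benzyloxy)-2-bromo-6-methoxybenzylidene]cyclohexa-2,4-dien-1-one (ortho-quinone methide) | O=C1C=C(OCc2ccccc2)C=CC1=Cc1c(OC)cc(OCc2ccccc2)cc1Br
F11 | step 11 | (3R,4S)-7-(benzyloxy)-3-[2-(benzyloxy)-4,5-dimethoxyphenyl]-4-[4-(benzyloxy)-2-bromo-6-methoxyphenyl]chroman-2-one | COc1cc(OCc2ccccc2)c(cc1OC)[C@@H]1C(=O)Oc2cc(OCc3ccccc3)ccc2[C@H]1c1c(OC)cc(OCc2ccccc2)cc1Br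
F12 | step 11 | 5-(benzyloxy)-2-{(1S,2R)-1-[4-(benzyloxy)-2-bromo-6-methoxyphenyl]-2-[2-(benzyloxy)-4,5-dimethoxyphenyl]-3-hydroxypropyl}phenol | COc1cc(OCc2ccccc2)c(cc1OC)[C@H](CO)[C@@H](c1ccc(OCc2ccccc2)cc1O)c1c(OC)cc(OCc2ccccc2)cc1Br
F13 | step 16 | (S)-3-Ar*-4-ArA-but-1-ene (vinyl in place of Bpin, same spatial arrangement as 28) | COc1cc(OCc2ccccc2)c(cc1OC)[C@@H]1COc2cc(OCc3ccccc3)ccc2[C@H]1c1c(OC)cc(OCc2ccccc2)cc1[C@@H](Cc1ccc(OCc2ccccc2)cc1OCOC)C=C
F14 | step 16 | (3R)-3-Ar*-4-ArA-butane-1,2-diol (mixture at C2) | COc1cc(OCc2ccccc2)c(cc1OC)[C@@H]1COc2cc(OCc3ccccc3)ccc2[C@H]1c1c(OC)cc(OCc2ccccc2)cc1[C@@H](Cc1ccc(OCc2ccccc2)cc1OCOC)C(O)CO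
F15 | step 16 | (R)-2-Ar*-3-ArA-propanal | COc1cc(OCc2ccccc2)c(cc1OC)[C@@H]1COc2cc(OCc3ccccc3)ccc2[C@H]1c1c(OC)cc(OCc2ccccc2)cc1[C@@H](Cc1ccc(OCc2ccccc2)cc1OCOC)C=O
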